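## Retrosynthetic overview

1. Target 16 comes from hydrogenolysis of the two catechol benzyl ethers of 15, and 15 from lipase-mediated removal of the C7 acetate of 14 with the lactone kept intact.
2. 14 comes from Rh/(R)-SEGPHOS asymmetric 1,4-addition of arylboronic acid 13 to 7-acetoxycoumarin 12; this sets C4, the only stereocentre.
3. 12 comes from 7-hydroxycoumarin 11, made by Wittig olefination/lactonisation of salicylaldehyde 7.
4. 7 comes from Vilsmeier formylation of bibenzyl resorcinol 5, made by Horner–Wadsworth–Emmons coupling of 1 and 2 followed by hydrogenation.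
5. Ring order: the three benzene rings are bought; the only ring built is the pyranone (step 4), whose C3=C4 bond is saturated in the asymmetric step.

Assumption: 2,4-bis(benzyloxy)benzaldehyde, diethyl (3,4-dimethoxybenzyl)phosphonate, ethyl (triphenylphosphoranylidene)acetate and [3,4-bis(benzyloxy)phenyl]boronic acid are taken as catalogue compounds.

## Route

Step 1
Reactants: 1 2,4-bis(benzyloxy)benzaldehyde; 2 diethyl (3,4-dimethoxybenzyl)phosphonate
Product: 4 (E)-2,4-bis(benzyloxy)-1-[2-(3,4-dimethoxyphenyl)ethenyl]benzene, via potassium phosphonate carbanion 3 (not isolated)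
Conditions: KOtBu, THF, 0 °C → rt
Reagents that add atoms: none
Why: Horner–Wadsworth–Emmons olefination: the benzylic phosphonate carbanion adds to the non-enolisable aldehyde and the oxaphosphetane collapses to the E-stilbene, whose geometry does not matter because the alkene is hydrogenated next.

Step 2
Reactants: 4 (E)-2,4-bis(benzyloxy)-1-[2-(3,4-dimethoxyphenyl)ethenyl]benzene
Product: 5 4-[2-(3,4-dimethoxyphenyl)ethyl]benzene-1,3-diol
Conditions: H2 (1 atm), 10% Pd/C, EtOAc–EtOH, rt
Reagents that add atoms: none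
Why: Heterogeneous catalytic hydrogenation saturates the stilbene C=C and hydrogenolyses both benzyl aryl ethers in one operation, while the methyl ethers are inert.

Step 3
Reactants: 5 4-[2-(3,4-dimethoxyphenyl)ethyl]benzene-1,3-diol
Product: 7 5-[2-(3,4-dimethoxyphenyl)ethyl]-2,4-dihydroxybenzaldehyde, via aryl iminium chloride 6 (not isolated)
Conditions: POCl3, DMF, MeCN, 0 °C → rt; then H2O, 50 °C
Reagents that add atoms: N,N-dimethylformamide CN(C)C=O; water O
Why: Vilsmeier–Haack formylation: the chloroiminium ion attacks the resorcinol ring at the one unhindered position ortho to one OH and para to the other (the dimethoxyphenyl ring is far less nucleophilic and the position between the hydroxyls is crowded), and water hydrolyses the iminium to the aldehyde.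

Step 4
Reactants: 7 5-[2-(3,4-dimethoxyphenyl)ethyl]-2,4-dihydroxybenzaldehyde; 8 ethyl (triphenylphosphoranylidene)acetate
Product: 11 6-[2-(3,4-dimethoxyphenyl)ethyl]-7-hydroxy-2H-chromen-2-one, via E-cinnamate ester 9 (not isolated), via Z-cinnamate ester 10 (not isolated)
Conditions: PhNEt2, reflux (about 215 °C)
Reagents that add atoms: none
Why: Wittig olefination with the stabilised ylide gives the 2-hydroxycinnamate, which at this temperature isomerises E→Z and lactonises with loss of ethanol to close the pyranone ring (Wittig–lactonisation coumarin synthesis).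

Step 5
Reactants: 11 6-[2-(3,4-dimethoxyphenyl)ethyl]-7-hydroxy-2H-chromen-2-one
Product: 12 6-[2-(3,4-dimethoxyphenyl)ethyl]-2-oxo-2H-chromen-7-yl acetate
Conditions: Ac2O, pyridine, cat. DMAP, rt
Reagents that add atoms: acetic anhydride CC(=O)OC(C)=O
Why: DMAP-catalysed O-acetylation of the only free phenol; the acetate makes the C7 oxygen a weaker donor, so the coumarin is a better Michael acceptor, and it is the handle for the later enzymatic unmasking.

Step 6
Reactants: 12 6-[2-(3,4-dimethoxyphenyl)ethyl]-2-oxo-2H-chromen-7-yl acetate; 13 [3,4-bis(benzyloxy)phenyl]boronic acid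
Product: 14 (4R)-4-[3,4-bis(benzyloxy)phenyl]-6-[2-(3,4-dimethoxyphenyl)ethyl]-2-oxo-3,4-dihydro-2H-chromen-7-yl acetate
Conditions: Rh(acac)(C2H4)2 (3 mol %), (R)-SEGPHOS (3.3 mol %), 13 (5 equiv, two portions), dioxane–H2O (10:1), 60 °C
Reagents that add atoms: none
Why: Hayashi–Miyaura rhodium-catalysed asymmetric 1,4-addition: the aryl–Rh(I)/(R)-SEGPHOS complex carbometalates the coumarin C3=C4 bond on the C4 Si face, creating the only stereocentre as 4R by analogy with simple coumarins, and water protonates the rhodium enolate under neutral conditions that spare the aryl acetate and the lactone.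

Step 7
Reactants: 14 (4R)-4-[3,4-bis(benzyloxy)phenyl]-6-[2-(3,4-dimethoxyphenyl)ethyl]-2-oxo-3,4-dihydro-2H-chromen-7-yl acetate
Product: 15 (4R)-4-[3,4-bis(benzyloxy)phenyl]-6-[2-(3,4-dimethoxyphenyl)ethyl]-7-hydroxy-3,4-dihydro-2H-chromen-2-one
Conditions: lipase (immobilised Candida antarctica lipase B, a serine hydrolase, EC 3.1.1.3), n-BuOH (10 equiv), MTBE, 40 °C
Reagents that add atoms: none
Why: Lipase-catalysed transesterification: the small acetyl group enters the acyl pocket and is passed via the acyl-enzyme to n-butanol, whereas the lactone carbonyl with its β,β-diaryl-substituted chain should not be accepted, so the phenol is released under neutral anhydrous conditions without ring opening or risk to C4.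

Step 8
Reactants: 15 (4R)-4-[3,4-bis(benzyloxy)phenyl]-6-[2-(3,4-dimethoxyphenyl)ethyl]-7-hydroxy-3,4-dihydro-2H-chromen-2-one
Product: 16 (4R)-4-(3,4-dihydroxyphenyl)-6-[2-(3,4-dimethoxyphenyl)ethyl]-7-hydroxy-3,4-dihydro-2H-chromen-2-one
Conditions: H2 (1 atm), 10% Pd/C, EtOAc–THF, rt
Reagents that add atoms: none
Why: Pd-catalysed hydrogenolysis cleaves the two benzyl aryl ethers to the catechol in a neutral, non-nucleophilic solvent; the methyl ethers, the aryl lactone and the C4 stereocentre (C–C bonds only) are untouched.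

## Compound list

1 | 2,4-bis(benzyloxy)benzaldehyde | O=Cc1ccc(OCc2ccccc2)cc1OCc1ccccc1 | starting material
2 | diethyl (3,4-dimethoxybenzyl)phosphonate | CCOP(=O)(Cc1ccc(OC)c(OC)c1)OCC | starting material
3 | potassium (diethoxyphosphoryl)(3,4-dimethoxyphenyl)methanide | CCOP(=O)(OCC)[CH-]c1ccc(OC)c(OC)c1.[K+] | intermediate
4 | (E)-2,4-bis(benzyloxy)-1-[2-(3,4-dimethoxyphenyl)ethenyl]benzene | COc1ccc(/C=C/c2ccc(OCc3ccccc3)cc2OCc2ccccc2)cc1OC | intermediate
5 | 4-[2-(3,4-dimethoxyphenyl)ethyl]benzene-1,3-diol | COc1ccc(CCc2ccc(O)cc2O)cc1OC | intermediate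
6 | N-{5-[2-(3,4-dimethoxyphenyl)ethyl]-2,4-dihydroxybenzylidene}-N-methylmethanaminium chloride | C[N+](C)=Cc1cc(CCc2ccc(OC)c(OC)c2)c(O)cc1O.[Cl-] | intermediate
7 | 5-[2-(3,4-dimethoxyphenyl)ethyl]-2,4-dihydroxybenzaldehyde | COc1ccc(CCc2cc(C=O)c(O)cc2O)cc1OC | intermediate
8 | ethyl (triphenylphosphoranylidene)acetate | CCOC(=O)C=P(c1ccccc1)(c1ccccc1)c1ccccc1 | starting material
9 | ethyl (E)-3-{5-[2-(3,4-dimethoxyphenyl)ethyl]-2,4-dihydroxyphenyl}prop-2-enoate | CCOC(=O)/C=C/c1cc(CCc2ccc(OC)c(OC)c2)c(O)cc1O | intermediate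
10 | ethyl (Z)-3-{5-[2-(3,4-dimethoxyphenyl)ethyl]-2,4-dihydroxyphenyl}prop-2-enoate | CCOC(=O)/C=C\c1cc(CCc2ccc(OC)c(OC)c2)c(O)cc1O | intermediate
11 | 6-[2-(3,4-dimethoxyphenyl)ethyl]-7-hydroxy-2H-chromen-2-one | COc1ccc(CCc2cc3ccc(=O)oc3cc2O)cc1OC | intermediate
12 | 6-[2-(3,4-dimethoxyphenyl)ethyl]-2-oxo-2H-chromen-7-yl acetate | COc1ccc(CCc2cc3ccc(=O)oc3cc2OC(C)=O)cc1OC | intermediate
13 | [3,4-bis(benzyloxy)phenyl]boronic acid | OB(O)c1ccc(OCc2ccccc2)c(OCc2ccccc2)c1 | starting material
14 | (4R)-4-[3,4-bis(benzyloxy)phenyl]-6-[2-(3,4-dimethoxyphenyl)ethyl]-2-oxo-3,4-dihydro-2H-chromen-7-yl acetate | COc1ccc(CCc2cc3c(cc2OC(C)=O)OC(=O)C[C@@H]3c2ccc(OCc3ccccc3)c(OCc3ccccc3)c2)cc1OC | intermediate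
15 | (4R)-4-[3,4-bis(benzyloxy)phenyl]-6-[2-(3,4-dimethoxyphenyl)ethyl]-7-hydroxy-3,4-dihydro-2H-chromen-2-one | COc1ccc(CCc2cc3c(cc2O)OC(=O)C[C@@H]3c2ccc(OCc3ccccc3)c(OCc3ccccc3)c2)cc1OC | intermediate
16 | (4R)-4-(3,4-dihydroxyphenyl)-6-[2-(3,4-dimethoxyphenyl)ethyl]-7-hydroxy-3,4-dihydro-2H-chromen-2-one | COc1ccc(CCc2cc3c(cc2O)OC(=O)C[C@@H]3c2ccc(O)c(O)c2)cc1OC | target

## Summary

Total step count: 8. Longest linear sequence: 8 steps (1 and 2 to 16).

Steps most likely to fail, each with a fallback:

Step 6 (asymmetric 1,4-addition; the acceptor carries a 7-oxygen substituent and the boronic acid is electron-rich and may protodeboronate before it adds). The fallback sets out from 12 and comes back at 14. Oxidative Heck coupling of 12 with 13 (Pd(OAc)2, 1,10-phenanthroline, O2, DMF, 80 °C) gives the achiral 4-arylcoumarin 7-acetoxy-4-[3,4-bis(benzyloxy)phenyl]-6-[2-(3,4-dimethoxyphenyl)ethyl]-2H-chromen-2-one F1. The stereocentre is then set by hydride instead of aryl delivery: copper hydride-catalysed asymmetric conjugate reduction (Cu(OAc)2, DTBM-SEGPHOS, (EtO)2MeSiH, t-BuOH, toluene, rt) gives 14. The ligand antipode is the one that gives the 4R lactone, chosen by a test reduction and chiral HPLC; t-BuOH releases the lactone enolate and limits over-reduction.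

Step 7 (lipase deacetylation; the bulky substrate may react slowly, or the aryl lactone may be partly opened). The fallback sets out from 14 and comes back at 15. Instead of relying on chemoselectivity, the ester cleavage is driven to completion with a carboxylesterase (pig liver esterase, a hydrolase) in pH 7 phosphate buffer with acetone as cosolvent. Whatever lactone has opened is present as the seco acid (3R)-3-[3,4-bis(benzyloxy)phenyl]-3-{5-[2-(3,4-dimethoxyphenyl)ethyl]-2,4-dihydroxyphenyl}propanoic acid F2. The crude mixture is then heated with catalytic TsOH in toluene at 80 °C, which closes the six-membered aryl lactone again and gives 15; C4 is not enolisable and is unaffected.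

Step 4 (thermal Wittig–lactonisation at about 215 °C with two free phenols; tar or stalled E-ester is possible). The fallback sets out from 7 and comes back at 11. Knoevenagel condensation of 7 with Meldrum's acid (cat. piperidinium acetate, EtOH, 70 °C) closes the pyranone ring under mild conditions and gives 6-[2-(3,4-dimethoxyphenyl)ethyl]-7-hydroxy-2-oxo-2H-chromene-3-carboxylic acid F3. Silver-catalysed protodecarboxylation (Ag2CO3 10 mol %, cat. AcOH, DMSO, 120 °C) then gives 11.

Further compounds
F1 | step 6 | 7-acetoxy-4-[3,4-bis(benzyloxy)phenyl]-6-[2-(3,4-dimethoxyphenyl)ethyl]-2H-chromen-2-one | COc1ccc(CCc2cc3c(cc2OC(C)=O)oc(=O)cc3-c2ccc(OCc3ccccc3)c(OCc3ccccc3)c2)cc1OC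
F2 | step 7 | (3R)-3-[3,4-bis(benzyloxy)phenyl]-3-{5-[2-(3,4-dimethoxyphenyl)ethyl]-2,4-dihydroxyphenyl}propanoic acid | OC(=O)C[C@@H](c1cc(CCc2ccc(OC)c(OC)c2)c(O)cc1O)c1ccc(OCc2ccccc2)c(OCc2ccccc2)c1
F3 | step 4 | 6-[2-(3,4-dimethoxyphenyl)ethyl]-7-hydroxy-2-oxo-2H-chromene-3-carboxylic acid | COc1ccc(CCc2cc3cc(C(=O)O)c(=O)oc3cc2O)cc1OC
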